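**Plan**

1. Retrosynthesis: the quinone ring is traced back to a p-methoxyphenol (C2′–OH free, C5′–OMe lost on oxidation). The C3–H stereocentre is traced back to the C3=C4 double bond of a 3-aryl-2H-chromene. That double bond is cut into an ylide carbon (C4) and an aryl ketone (C3), and the O1–C2 ether into a phenoxide and an α-bromo ketone.
2. Enabling feature: ring A (C4a–C8a, O1 on C8a, OMe on C6–C8) and the quinone ring (C1′–C6′, where C2′=O is an oxidised phenol and C5′=O an oxidised p-OMe) are the same 2-oxy-3,4,5-trimethoxyphenyl unit. C4 and C3 are the ortho-benzylic carbons of the two copies, so both halves come from 2,3,4-trimethoxyphenol and C3–C4 is a stilbene-type bond across the three-atom O1–C2 tether.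
3. Forward order: phenol → ring-A salicyl phosphonium salt and ring-B α-bromo ketone → one-flask O-alkylation (O1–C2) and intramolecular Wittig closure of the pyran ring (C3=C4) → hydrogenation → debenzylation → oxidation of ring B to the quinone.
4. Stereochemistry: the only stereocentre (C3, S) is set by catalyst-controlled iridium asymmetric hydrogenation of C3=C4 and is not touched afterwards.

Key step: step 8

Remark: C3 of the target as drawn is S (CIP order C2 > C1′ > C4 > H); the same descriptor and spatial arrangement hold for the 3-arylchromans 13 and 14.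

**Route**

Step 1
Reactants: 1 2,3,4-trimethoxybenzaldehyde
Product: 3 2,3,4-trimethoxyphenol, via 2,3,4-trimethoxyphenyl formate 2 (not isolated)
Conditions: 30% aq. H2O2, H2SO4 (cat.), MeOH, rt
Reagents that add atoms: hydrogen peroxide, OO
Why: Acid-catalysed Dakin oxidation, in which the aryl group activated by its ortho and para methoxy groups migrates to oxygen and the resulting formate is methanolysed in the same flask.

Step 2
Reactants: 3 2,3,4-trimethoxyphenol
Product: 4 2-hydroxy-3,4,5-trimethoxybenzaldehyde
Conditions: MgCl2, Et3N, (CH2O)n, MeCN, reflux; aq. HCl work-up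
Reagents that add atoms: paraformaldehyde (as formaldehyde), C=O
Why: Magnesium-mediated ortho-formylation (Casnati–Skattebøl type), in which the magnesium phenoxide delivers formaldehyde to the only free ortho position and a second equivalent of formaldehyde oxidises the salicyl alkoxide to the aldehyde.

Step 3
Reactants: 4 2-hydroxy-3,4,5-trimethoxybenzaldehyde
Product: 5 2-(hydroxymethyl)-4,5,6-trimethoxyphenol
Conditions: NaBH4, MeOH, 0 °C
Reagents that add atoms: none
Why: Borohydride reduction of an aryl aldehyde, the only reducible group present.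

Step 4
Reactants: 5 2-(hydroxymethyl)-4,5,6-trimethoxyphenol
Product: 6 (2-hydroxy-3,4,5-trimethoxybenzyl)triphenylphosphonium bromide
Conditions: Ph3P·HBr, MeCN, reflux
Reagents that add atoms: triphenylphosphine hydrobromide, [Br-].c1ccc(cc1)[PH+](c1ccccc1)c1ccccc1
Why: Acid-promoted SN1-type substitution of the electron-rich salicyl alcohol by triphenylphosphine, the standard entry to (2-hydroxybenzyl)phosphonium salts.

Step 5
Reactants: 3 2,3,4-trimethoxyphenol
Product: 8 1-(2-hydroxy-3,4,5-trimethoxyphenyl)ethanone, via 2,3,4-trimethoxyphenyl acetate 7 (not isolated)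
Conditions: Ac2O, BF3·OEt2, 80 °C; aq. NaOAc work-up
Reagents that add atoms: acetic anhydride, CC(=O)OC(C)=O
Why: O-Acetylation followed by Lewis-acid Fries rearrangement, which should place the acyl group at the single free ortho position because the para position carries OMe and the product is held as the chelated o-hydroxy ketone.

Step 6
Reactants: 8 1-(2-hydroxy-3,4,5-trimethoxyphenyl)ethanone
Product: 9 1-[2-(benzyloxy)-3,4,5-trimethoxyphenyl]ethanone
Conditions: BnBr, K2CO3, DMF, 60 °C
Reagents that add atoms: benzyl bromide, BrCc1ccccc1
Why: Williamson etherification, which masks the ring-B phenol as the only non-methyl ether so that this oxygen stays distinguishable and cannot close onto the later α-bromo ketone.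

Step 7
Reactants: 9 1-[2-(benzyloxy)-3,4,5-trimethoxyphenyl]ethanone
Product: 10 1-[2-(benzyloxy)-3,4,5-trimethoxyphenyl]-2-bromoethanone
Conditions: CuBr2 (2 equiv), EtOAc/CHCl3, reflux
Reagents that add atoms: copper(II) bromide, [Cu+2].[Br-].[Br-]
Why: Copper(II) bromide α-bromination through the enol, a method that is selective for the α-carbon of aryl methyl ketones over electron-rich rings and stops at the monobromide.

Step 8
Reactants: 6 (2-hydroxy-3,4,5-trimethoxybenzyl)triphenylphosphonium bromide; 10 1-[2-(benzyloxy)-3,4,5-trimethoxyphenyl]-2-bromoethanone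
Product: 12 3-[2-(benzyloxy)-3,4,5-trimethoxyphenyl]-6,7,8-trimethoxy-2H-chromene, via O-phenacylated phosphonium bromide 11 (not isolated)
Conditions: K2CO3, DMF, rt; then t-BuOK, THF, 0 °C to 50 °C
Reagents that add atoms: none
Why: The phenoxide of 6 is O-alkylated by the α-bromo ketone to give the O1–C2 tether; deprotonation at the benzylic phosphonium carbon then gives a semi-stabilised ylide whose carbon (C4) adds to the aryl ketone carbonyl (C3), and the oxaphosphetane collapses to C3=C4 and triphenylphosphine oxide (intramolecular Wittig olefination). The closest known reaction type is the Wittig ring closure of O-acylated or O-phenacylated (2-hydroxybenzyl)phosphonium salts to benzofurans and 3-substituted 2H-chromenes. The pyran ring closes in a 6-exo-trig mode, the ylide carbon attacking the exocyclic C=O to give the six-membered ring C4–C4a–C8a–O1–C2–C3. No stereocentre is formed; the double bond is endocyclic and C3 is left prochiral for step 9. The step needs O- over C-alkylation and olefination over enolate chemistry of the α-aryloxy ketone: the first is secured by using the weak base before the strong one, so that only the phenoxide is present during alkylation, the second by the six-membered proximity of ylide and carbonyl and the irreversible loss of the phosphine oxide. The benzyl ether keeps the ring-B oxygen from competing as a nucleophile.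

Step 9
Reactants: 12 3-[2-(benzyloxy)-3,4,5-trimethoxyphenyl]-6,7,8-trimethoxy-2H-chromene
Product: 13 (3S)-3-[2-(benzyloxy)-3,4,5-trimethoxyphenyl]-6,7,8-trimethoxychromane
Conditions: H2 (50 bar), [Ir(cod)(L*)]BArF (2 mol%; L* = phosphinite–oxazoline N,P ligand, enantiomer chosen for the S product), CH2Cl2, rt
Reagents that add atoms: none
Why: Iridium-catalysed asymmetric hydrogenation of a trisubstituted aryl alkene of the 3-aryl-2H-chromene class should add hydrogen to one enantiotopic face of C3=C4 under control of the chiral N,P ligand, which creates the C3 stereocentre as S, while benzyl and methyl ethers are inert to this catalyst.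

Step 10
Reactants: 13 (3S)-3-[2-(benzyloxy)-3,4,5-trimethoxyphenyl]-6,7,8-trimethoxychromane
Product: 14 2,3,4-trimethoxy-6-[(3S)-6,7,8-trimethoxychroman-3-yl]phenol
Conditions: H2 (1 atm), 10% Pd/C, EtOAc/MeOH, rt
Reagents that add atoms: none
Why: Hydrogenolysis of the benzyl aryl ether frees the single phenol, and C3 carries no benzylic C–O bond, so the stereocentre and the chroman ring should be untouched.

Step 11
Reactants: 14 2,3,4-trimethoxy-6-[(3S)-6,7,8-trimethoxychroman-3-yl]phenol
Product: 15 abruquinone B
Conditions: PhI(OAc)2 (1.1 equiv), MeCN/H2O, 0 °C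
Reagents that add atoms: water, O
Why: Hypervalent-iodine oxidative demethylation of a p-methoxyphenol, in which ligand exchange at iodine on the only free phenol, attack of water at the para carbon C5′ and loss of methanol should give the 2,3-dimethoxy-1,4-benzoquinone while the fully etherified ring A and the C3 stereocentre are not involved.

**Compound list**

1 | 2,3,4-trimethoxybenzaldehyde | COc1ccc(C=O)c(OC)c1OC | starting material
2 | 2,3,4-trimethoxyphenyl formate | COc1ccc(OC=O)c(OC)c1OC | intermediate
3 | 2,3,4-trimethoxyphenol | COc1ccc(O)c(OC)c1OC | intermediate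
4 | 2-hydroxy-3,4,5-trimethoxybenzaldehyde | COc1cc(C=O)c(O)c(OC)c1OC | intermediate
5 | 2-(hydroxymethyl)-4,5,6-trimethoxyphenol | COc1cc(CO)c(O)c(OC)c1OC | intermediate
6 | (2-hydroxy-3,4,5-trimethoxybenzyl)triphenylphosphonium bromide | COc1cc(C[P+](c2ccccc2)(c2ccccc2)c2ccccc2)c(O)c(OC)c1OC.[Br-] | intermediate
7 | 2,3,4-trimethoxyphenyl acetate | COc1ccc(OC(C)=O)c(OC)c1OC | intermediate
8 | 1-(2-hydroxy-3,4,5-trimethoxyphenyl)ethanone | COc1cc(C(C)=O)c(O)c(OC)c1OC | intermediate
9 | 1-[2-(benzyloxy)-3,4,5-trimethoxyphenyl]ethanone | COc1cc(C(C)=O)c(OCc2ccccc2)c(OC)c1OC | intermediate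
10 | 1-[2-(benzyloxy)-3,4,5-trimethoxyphenyl]-2-bromoethanone | COc1cc(C(=O)CBr)c(OCc2ccccc2)c(OC)c1OC | intermediate
11 | {2-[2-(2-benzyloxy-3,4,5-trimethoxyphenyl)-2-oxoethoxy]-3,4,5-trimethoxybenzyl}triphenylphosphonium bromide | COc1cc(C[P+](c2ccccc2)(c2ccccc2)c2ccccc2)c(OCC(=O)c2cc(OC)c(OC)c(OC)c2OCc2ccccc2)c(OC)c1OC.[Br-] | intermediate
12 | 3-[2-(benzyloxy)-3,4,5-trimethoxyphenyl]-6,7,8-trimethoxy-2H-chromene | COc1cc2C=C(COc2c(OC)c1OC)c1cc(OC)c(OC)c(OC)c1OCc1ccccc1 | intermediate
13 | (3S)-3-[2-(benzyloxy)-3,4,5-trimethoxyphenyl]-6,7,8-trimethoxychromane | COc1cc([C@H]2COc3c(cc(OC)c(OC)c3OC)C2)c(OCc2ccccc2)c(OC)c1OC | intermediate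
14 | 2,3,4-trimethoxy-6-[(3S)-6,7,8-trimethoxychroman-3-yl]phenol | COc1cc([C@H]2COc3c(cc(OC)c(OC)c3OC)C2)c(O)c(OC)c1OC | intermediate
15 | abruquinone B, 2,3-dimethoxy-5-[(3S)-6,7,8-trimethoxychroman-3-yl]cyclohexa-2,5-diene-1,4-dione | COC1=C(OC)C(=O)C([C@H]2COc3c(cc(OC)c(OC)c3OC)C2)=CC1=O | target

**Step count and risks**

Total step count: 11. Longest linear sequence: 8 steps (steps 1, 5, 6, 7, 8, 9, 10, 11; the ring-A branch through steps 1, 2, 3, 4, 8, 9, 10, 11 is equally long).

Steps most likely to fail:

Step 8. The ylide may be quenched by proton transfer from the acidic α-aryloxy ketone, or may add too slowly to the hindered, electron-rich aryl ketone, so that aldol-type self-condensation and cleavage of the phenacyl ether take over. The fallback replaces ylide olefination by reductive carbonyl coupling at the same C3–C4 bond. It sets out from salicylaldehyde 4, which is O-alkylated with bromo ketone 10 (K2CO3, DMF, rt) to the keto aldehyde 2-{2-[2-(benzyloxy)-3,4,5-trimethoxyphenyl]-2-oxoethoxy}-3,4,5-trimethoxybenzaldehyde F1. Intramolecular McMurry coupling of this compound (TiCl4, Zn, pyridine, THF, reflux, high dilution) should give the 2H-chromene 12, where the route is rejoined.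

Step 9. Facial discrimination at the ortho-substituted aryl alkene may be insufficient, the hindered double bond may hydrogenate slowly, or it may migrate to the 4H-chromene before reduction. The fallback replaces asymmetric catalysis by resolution. It sets out from 12, which is hydrogenated over Pd/C (H2, 1 atm, EtOAc/MeOH), saturating C3=C4 and removing the benzyl group in one operation, to the racemic phenol 2,3,4-trimethoxy-6-(6,7,8-trimethoxychroman-3-yl)phenol F2. Preparative chromatography on a chiral stationary phase separates the enantiomers; the (R)-phenol 2,3,4-trimethoxy-6-[(3R)-6,7,8-trimethoxychroman-3-yl]phenol F3 is set aside and the (S)-enantiomer is compound 14, where the route is rejoined.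

Step 11. Over-oxidation in the aqueous medium may occur: oxidation of the electron-rich ring A, attack at C3′ leading to an ortho-quinone, or oxidation at the benzylic C3–H of the product with loss of configuration. The fallback releases the quinone under non-oxidising conditions. It sets out from 14, which is oxidised with PhI(OAc)2 in anhydrous methanol at 0 °C to the isolable quinone monoketal 2,3,4,4-tetramethoxy-6-[(3S)-6,7,8-trimethoxychroman-3-yl]cyclohexa-2,5-dien-1-one F4. After purification this is hydrolysed with dilute aqueous oxalic acid in THF at rt to give 15.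

**Further compounds**

F1 | step 8 | 2-{2-[2-(benzyloxy)-3,4,5-trimethoxyphenyl]-2-oxoethoxy}-3,4,5-trimethoxybenzaldehyde | COc1cc(C=O)c(OCC(=O)c2cc(OC)c(OC)c(OC)c2OCc2ccccc2)c(OC)c1OC
F2 | step 9 | 2,3,4-trimethoxy-6-(6,7,8-trimethoxychroman-3-yl)phenol (racemate) | COc1cc(C2COc3c(cc(OC)c(OC)c3OC)C2)c(O)c(OC)c1OC
F3 | step 9 | 2,3,4-trimethoxy-6-[(3R)-6,7,8-trimethoxychroman-3-yl]phenol | COc1cc([C@@H]2COc3c(cc(OC)c(OC)c3OC)C2)c(O)c(OC)c1OC
F4 | step 11 | 2,3,4,4-tetramethoxy-6-[(3S)-6,7,8-trimethoxychroman-3-yl]cyclohexa-2,5-dien-1-one | COC1=C(OC)C(OC)(OC)C=C([C@H]2COc3c(cc(OC)c(OC)c3OC)C2)C1=O
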